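**Plan**

1. Atom names: ring A carbons are C-a (CH bearing the CH2 linker), C-b (CH–isopropenyl), C-c and C-d (CH2–CH2), C-e (epoxide C–CH3) and C-f (epoxide CH); ring B carbons are C-p (CH bearing the side chain), C-q (CHBr) and C-r (C(CH3)OH).
2. Enabling feature: the C-e/C-f epoxide is a masked cyclohexene double bond lying opposite the C-b–C-c bond, with CH3 on C-e "para" to C-b and the side chain on C-a "ortho" to it. This is the retron of a Diels–Alder reaction between the diene C-d=C-e(CH3)–C-f=C-a(CH2X) and an acrylic dienophile C-b=C-c, whose acyl group stands for the isopropenyl group.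
3. Cuts (retro): the silyl ether on the C-r oxygen; the inter-ring C=CH2 (Wittig) and its CH2–C(=O) bond (Fukuyama acylation); the epoxide; ring A by retro-[4+2] (C-c–C-d and C-a–C-b); ring B by a second retro-[4+2], then C-q–Br and C-r–CH3.
4. Forward: ring A is closed first and taken to epoxy iodide 12; ring B is built separately as thioester 20; the two are joined, methylenated and deprotected.
5. Stereochemistry: C-a from the auxiliary-controlled endo Diels–Alder reaction; C-b by equilibration to trans; C-e and C-f by hydroxyl-directed epoxidation from the CH2OH on C-a; C-q by axial bromination anti to the auxiliary-set acyl group on C-p; C-r by methyl addition anti to bromine (cis-bromohydrin); C-p finally equilibrated to equatorial.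

Key step: step 2

Assumption: compounds 1, 4 and 15 are taken as catalogue materials (4 and 15 are otherwise one N-acylation away from the commercial oxazolidinones).

**Route**

Step 1
Reactants: 1 (E)-tert-butyldimethyl{[3-(4,4,5,5-tetramethyl-1,3,2-dioxaborolan-2-yl)prop-2-en-1-yl]oxy}silane; 2 2-bromopropene
Product: 3 tert-butyldimethyl{[(2E)-4-methylpenta-2,4-dien-1-yl]oxy}silane
Conditions: Pd(PPh3)4 (3 mol %), K2CO3, THF–H2O, 60 °C (sealed vessel)
Reagents that add atoms: none
Why: Suzuki–Miyaura coupling of an (E)-alkenylboronate with an alkenyl bromide proceeds with retention of alkene geometry and gives the (E)-1,3-disubstituted diene in one step; no stereocentre is formed.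

Step 2
Reactants: 3 tert-butyldimethyl{[(2E)-4-methylpenta-2,4-dien-1-yl]oxy}silane; 4 (S)-3-acryloyl-4-benzyloxazolidin-2-one
Product: 5 (S)-4-benzyl-3-[(1R,2S)-2-{[(tert-butyldimethylsilyl)oxy]methyl}-4-methylcyclohex-3-ene-1-carbonyl]oxazolidin-2-one
Conditions: Et2AlCl (1.4 equiv), CH2Cl2, −78 °C; 1 M HCl quench
Reagents that add atoms: none
Why: Diene 3 in its s-cis form adds in a concerted, asynchronous [4+2] cycloaddition to the acrylimide held as a cationic bidentate aluminium chelate, the closest known reaction type being the auxiliary-controlled Lewis-acid Diels–Alder reaction of N-acryloyloxazolidinones with acyclic dienes. Ring A closes in one intermolecular suprafacial–suprafacial event that makes the C-c–C-d and C-a–C-b bonds and leaves the C-e=C-f double bond, with its methyl group, exactly where the epoxide is needed. Regiochemistry is doubly secured, because the 3-methyl group ("para" rule) and the 1-CH2OTBS group ("ortho" rule) both put the largest diene coefficient on the unsubstituted terminus C-d, which bonds to the acrylate β-carbon C-c. C-b is set by the auxiliary, whose benzyl group shields one face of the chelated s-cis dienophile so that the diene adds to the Cα-si face, and C-a is set relative to C-b by the endo transition state, which with the (E)-diene gives the cis (1R,2S) adduct. The step needs endo and π-facial selectivity and survival of the allylic silyl ether, which the rigid chelate and the low temperature should secure; C-a fixed here is the centre from which C-b, C-e and C-f are later derived.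

Step 3
Reactants: 5 (S)-4-benzyl-3-[(1R,2S)-2-{[(tert-butyldimethylsilyl)oxy]methyl}-4-methylcyclohex-3-ene-1-carbonyl]oxazolidin-2-one
Product: 6 (1R,2S)-2-{[(tert-butyldimethylsilyl)oxy]methyl}-4-methylcyclohex-3-ene-1-carboxylic acid
Conditions: LiOH, H2O2, THF–H2O, 0 °C; Na2SO3; 1 M HCl to pH 3
Reagents that add atoms: hydrogen peroxide (OO)
Why: Evans LiOOH hydrolysis, in which the hydroperoxide anion attacks the exocyclic imide carbonyl selectively even for α-branched acyl groups, releases the acid without touching C-a or C-b and returns the auxiliary.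

Step 4
Reactants: 6 (1R,2S)-2-{[(tert-butyldimethylsilyl)oxy]methyl}-4-methylcyclohex-3-ene-1-carboxylic acid
Product: 7 1-[(1R,2S)-2-{[(tert-butyldimethylsilyl)oxy]methyl}-4-methylcyclohex-3-en-1-yl]ethan-1-one (cis)
Conditions: MeLi (2.2 equiv), Et2O, 0 °C; NH4Cl
Reagents that add atoms: methyllithium ([Li]C)
Why: Addition of two equivalents of methyllithium to a carboxylic acid gives a stable dilithio gem-diolate that collapses to the methyl ketone only on work-up (classical acid-to-methyl-ketone conversion), leaving C-a unchanged.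

Step 5
Reactants: 7 1-[(1R,2S)-2-{[(tert-butyldimethylsilyl)oxy]methyl}-4-methylcyclohex-3-en-1-yl]ethan-1-one
Product: 8 1-[(1S,2S)-2-{[(tert-butyldimethylsilyl)oxy]methyl}-4-methylcyclohex-3-en-1-yl]ethan-1-one (trans)
Conditions: NaOMe (0.3 equiv), MeOH, 25 °C; recovered 7 resubmitted
Reagents that add atoms: none
Why: Thermodynamic epimerisation of a Diels–Alder cis adduct by enolisation–reprotonation at C-b should favour the trans isomer, in which both substituents are pseudo-equatorial, the non-enolisable C-a being the controlling centre.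

Step 6
Reactants: 8 1-[(1S,2S)-2-{[(tert-butyldimethylsilyl)oxy]methyl}-4-methylcyclohex-3-en-1-yl]ethan-1-one
Product: 9 tert-butyldimethyl{[(1S,6S)-3-methyl-6-(prop-1-en-2-yl)cyclohex-2-en-1-yl]methoxy}silane
Conditions: Ph3PCH3Br, KOtBu, THF, 0 → 25 °C
Reagents that add atoms: methyltriphenylphosphonium bromide (C[P+](c1ccccc1)(c1ccccc1)c1ccccc1.[Br-])
Why: Wittig methylenation converts the acetyl group into the isopropenyl group, and any enolisation under the basic conditions only returns C-b to the favoured trans configuration.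

Step 7
Reactants: 9 tert-butyldimethyl{[(1S,6S)-3-methyl-6-(prop-1-en-2-yl)cyclohex-2-en-1-yl]methoxy}silane
Product: 10 [(1S,6S)-3-methyl-6-(prop-1-en-2-yl)cyclohex-2-en-1-yl]methanol
Conditions: TBAF, THF, 0 → 25 °C; NH4Cl
Reagents that add atoms: none
Why: Fluoride desilylation of the primary TBS ether unmasks the homoallylic hydroxyl group that is needed as a directing group.

Step 8
Reactants: 10 [(1S,6S)-3-methyl-6-(prop-1-en-2-yl)cyclohex-2-en-1-yl]methanol
Product: 11 [(1R,2S,3S,6S)-6-methyl-3-(prop-1-en-2-yl)-7-oxabicyclo[4.1.0]heptan-2-yl]methanol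
Conditions: VO(acac)2 (5 mol %), t-BuOOH, CH2Cl2, 0 → 25 °C
Reagents that add atoms: tert-butyl hydroperoxide (CC(C)(C)OO)
Why: Vanadium-catalysed hydroxyl-directed epoxidation of a homoallylic alcohol delivers oxygen from the alkoxide-bound peroxo complex to the face of the C-e=C-f double bond that carries the CH2OH group, which sets C-e and C-f cis to the side chain on C-a and should prefer the proximal trisubstituted alkene over the more remote, less nucleophilic isopropenyl group.

Step 9
Reactants: 11 [(1R,2S,3S,6S)-6-methyl-3-(prop-1-en-2-yl)-7-oxabicyclo[4.1.0]heptan-2-yl]methanol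
Product: 12 (1S,4S,5R,6R)-5-(iodomethyl)-1-methyl-4-(prop-1-en-2-yl)-7-oxabicyclo[4.1.0]heptane
Conditions: PPh3, I2, imidazole, CH2Cl2, 0 °C
Reagents that add atoms: iodine (II)
Why: Garegg–Samuelsson (Appel-type) iodination converts the primary alcohol into the iodide under buffered, non-acidic conditions that a trisubstituted epoxide should tolerate; no stereocentre is involved.

Step 10
Reactants: 13 but-3-en-2-one (methyl vinyl ketone)
Product: 14 (buta-1,3-dien-2-yloxy)tri(propan-2-yl)silane
Conditions: TIPSOTf, Et3N, Et2O, 0 °C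
Reagents that add atoms: triisopropylsilyl trifluoromethanesulfonate (CC(C)[Si](C(C)C)(C(C)C)OS(=O)(=O)C(F)(F)F)
Why: Soft enolisation of the enone with a silyl triflate and an amine base gives the robust 2-silyloxydiene (silyl dienol ether formation).

Step 11
Reactants: 14 (buta-1,3-dien-2-yloxy)tri(propan-2-yl)silane; 15 (R)-3-acryloyl-4-benzyloxazolidin-2-one
Product: 16 (R)-4-benzyl-3-[(S)-4-{[tri(propan-2-yl)silyl]oxy}cyclohex-3-ene-1-carbonyl]oxazolidin-2-one
Conditions: Et2AlCl (1.4 equiv), CH2Cl2, −78 °C; NaHCO3 work-up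
Reagents that add atoms: none
Why: In this second Evans auxiliary-controlled Diels–Alder reaction the 2-silyloxy group directs "para" regiochemistry and the (R)-benzyl auxiliary exposes the Cα-re face of the chelated acrylimide, which sets C-p as (S) and delivers a regiodefined silyl enol ether that marks C-q for bromination.

Step 12
Reactants: 16 (R)-4-benzyl-3-[(S)-4-{[tri(propan-2-yl)silyl]oxy}cyclohex-3-ene-1-carbonyl]oxazolidin-2-one
Product: 17 (R)-4-benzyl-3-[(1S,3R)-3-bromo-4-oxocyclohexane-1-carbonyl]oxazolidin-2-one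
Conditions: NBS, THF–H2O, 0 °C; crude product used at once
Reagents that add atoms: N-bromosuccinimide (O=C1CCC(=O)N1Br)
Why: Electrophilic bromination of a silyl enol ether is regiospecific for the enol carbon C-q and occurs by stereoelectronically controlled axial attack on the half-chair that has the acyl group on C-p equatorial, which should give the trans (axial) α-bromoketone with C-q = R.

Step 13
Reactants: 17 (R)-4-benzyl-3-[(1S,3R)-3-bromo-4-oxocyclohexane-1-carbonyl]oxazolidin-2-one
Product: 18 (R)-4-benzyl-3-[(1S,3R,4S)-3-bromo-4-hydroxy-4-methylcyclohexane-1-carbonyl]oxazolidin-2-one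
Conditions: CeCl3, MeMgBr, THF, −78 °C; NH4Cl at −78 °C
Reagents that add atoms: methylmagnesium bromide (C[Mg]Br)
Why: Organocerium 1,2-addition to an α-haloketone under Cornforth (polar Felkin–Anh) control places the methyl group anti to the axial C–Br bond, which is also the axial trajectory, so that OH ends cis to Br (the cis-bromohydrin, C-r = S), while the non-basic reagent should spare the imide and avoid bromine–metal exchange.

Step 14
Reactants: 18 (R)-4-benzyl-3-[(1S,3R,4S)-3-bromo-4-hydroxy-4-methylcyclohexane-1-carbonyl]oxazolidin-2-one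
Product: 19 (R)-4-benzyl-3-[(1S,3R,4S)-3-bromo-4-methyl-4-[(triethylsilyl)oxy]cyclohexane-1-carbonyl]oxazolidin-2-one
Conditions: TESOTf, 2,6-lutidine, CH2Cl2, −78 → 0 °C
Reagents that add atoms: triethylsilyl trifluoromethanesulfonate (CC[Si](CC)(CC)OS(=O)(=O)C(F)(F)F)
Why: Silylation of the tertiary alcohol with a silyl triflate protects the cis-bromohydrin against base-induced semipinacol ring contraction in the later basic steps.

Step 15
Reactants: 19 (R)-4-benzyl-3-[(1S,3R,4S)-3-bromo-4-methyl-4-[(triethylsilyl)oxy]cyclohexane-1-carbonyl]oxazolidin-2-one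
Product: 20 S-ethyl (1S,3R,4S)-3-bromo-4-methyl-4-[(triethylsilyl)oxy]cyclohexane-1-carbothioate
Conditions: EtSH, n-BuLi, THF, 0 °C; NH4Cl
Reagents that add atoms: ethanethiol (CCS)
Why: Lithium ethanethiolate cleaves N-acyloxazolidinones selectively at the exocyclic carbonyl (thiolate transacylation), which gives the thioester needed for ketone synthesis and returns the auxiliary, while the hindered secondary bromide next to a quaternary carbon should not be displaced.

Step 16
Reactants: 12 (1S,4S,5R,6R)-5-(iodomethyl)-1-methyl-4-(prop-1-en-2-yl)-7-oxabicyclo[4.1.0]heptane; 20 S-ethyl (1S,3R,4S)-3-bromo-4-methyl-4-[(triethylsilyl)oxy]cyclohexane-1-carbothioate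
Product: 22 1-[(1S,3R,4S)-3-bromo-4-methyl-4-[(triethylsilyl)oxy]cyclohexyl]-2-[(1R,2R,3S,6S)-6-methyl-3-(prop-1-en-2-yl)-7-oxabicyclo[4.1.0]heptan-2-yl]ethan-1-one, via alkylzinc iodide 21 (not isolated)
Conditions: Zn, LiCl, THF, 25 °C; solution decanted from excess Zn; then 20, PdCl2(PPh3)2 (5 mol %), toluene, 25 °C; NH4Cl
Reagents that add atoms: none
Why: In this Fukuyama ketone synthesis zinc inserts into the primary C–I bond and the alkylzinc iodide, which cannot open the epoxide from the rear because CH2Zn and the epoxide oxygen are cis, is acylated by the thioester under palladium catalysis that should leave the unactivated secondary bromide, the epoxide and the silyl ether untouched; removing the excess zinc first keeps the metal away from the C–Br bond.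

Step 17
Reactants: 22 1-[(1S,3R,4S)-3-bromo-4-methyl-4-[(triethylsilyl)oxy]cyclohexyl]-2-[(1R,2R,3S,6S)-6-methyl-3-(prop-1-en-2-yl)-7-oxabicyclo[4.1.0]heptan-2-yl]ethan-1-one
Product: 23 1-[(1R,3R,4S)-3-bromo-4-methyl-4-[(triethylsilyl)oxy]cyclohexyl]-2-[(1R,2R,3S,6S)-6-methyl-3-(prop-1-en-2-yl)-7-oxabicyclo[4.1.0]heptan-2-yl]ethan-1-one
Conditions: NaOMe (0.2 equiv), MeOH–THF, 0 → 25 °C; minor epimer separated and re-equilibrated
Reagents that add atoms: none
Why: Thermodynamic epimerisation α to the ketone at C-p should favour 23, because only in the (1R) epimer can the acyl, bromo and methyl groups all be equatorial, while the cis-disposed CH2 and epoxide oxygen prevent the second enolate from opening the epoxide.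

Step 18
Reactants: 23 1-[(1R,3R,4S)-3-bromo-4-methyl-4-[(triethylsilyl)oxy]cyclohexyl]-2-[(1R,2R,3S,6S)-6-methyl-3-(prop-1-en-2-yl)-7-oxabicyclo[4.1.0]heptan-2-yl]ethan-1-one
Product: 24 {[(1S,2R,4R)-2-bromo-1-methyl-4-{3-[(1R,2R,3S,6S)-6-methyl-3-(prop-1-en-2-yl)-7-oxabicyclo[4.1.0]heptan-2-yl]prop-1-en-2-yl}cyclohexyl]oxy}triethylsilane
Conditions: Ph3PCH3Br, KOtBu, THF, 0 → 25 °C
Reagents that add atoms: methyltriphenylphosphonium bromide (C[P+](c1ccccc1)(c1ccccc1)c1ccccc1.[Br-])
Why: Wittig methylenation installs the 1,1-disubstituted alkene between the rings, and because the equatorial ketone 23 is both favoured at equilibrium and the faster-reacting epimer, C-p should not be eroded; the equatorial bromide has no anti-periplanar hydrogen for elimination.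

Step 19
Reactants: 24 {[(1S,2R,4R)-2-bromo-1-methyl-4-{3-[(1R,2R,3S,6S)-6-methyl-3-(prop-1-en-2-yl)-7-oxabicyclo[4.1.0]heptan-2-yl]prop-1-en-2-yl}cyclohexyl]oxy}triethylsilane
Product: 25 (1S,2R,4R)-2-bromo-1-methyl-4-{3-[(1R,2R,3S,6S)-6-methyl-3-(prop-1-en-2-yl)-7-oxabicyclo[4.1.0]heptan-2-yl]prop-1-en-2-yl}cyclohexan-1-ol (CNP0213097.1)
Conditions: TBAF, AcOH, THF, 0 → 25 °C
Reagents that add atoms: none
Why: Fluoride desilylation buffered with acetic acid removes the TES group without leaving a free alkoxide (which could trigger semipinacol contraction of the cis-bromohydrin) and without opening the epoxide, giving the target.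

**Compound list**

1 | (E)-tert-butyldimethyl{[3-(4,4,5,5-tetramethyl-1,3,2-dioxaborolan-2-yl)prop-2-en-1-yl]oxy}silane | CC(C)(C)[Si](C)(C)OC/C=C/B1OC(C)(C)C(C)(C)O1 | starting material
2 | 2-bromopropene | CC(Br)=C | starting material
3 | tert-butyldimethyl{[(2E)-4-methylpenta-2,4-dien-1-yl]oxy}silane | CC(=C)/C=C/CO[Si](C)(C)C(C)(C)C | intermediate
4 | (S)-3-acryloyl-4-benzyloxazolidin-2-one | C=CC(=O)N1[C@@H](Cc2ccccc2)COC1=O | starting material
5 | (S)-4-benzyl-3-[(1R,2S)-2-{[(tert-butyldimethylsilyl)oxy]methyl}-4-methylcyclohex-3-ene-1-carbonyl]oxazolidin-2-one | CC(C)(C)[Si](C)(C)OC[C@@H]1[C@H](C(=O)N2[C@@H](Cc3ccccc3)COC2=O)CCC(C)=C1 | intermediate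
6 | (1R,2S)-2-{[(tert-butyldimethylsilyl)oxy]methyl}-4-methylcyclohex-3-ene-1-carboxylic acid | CC(C)(C)[Si](C)(C)OC[C@@H]1[C@H](C(=O)O)CCC(C)=C1 | intermediate
7 | 1-[(1R,2S)-2-{[(tert-butyldimethylsilyl)oxy]methyl}-4-methylcyclohex-3-en-1-yl]ethan-1-one | CC(C)(C)[Si](C)(C)OC[C@@H]1[C@H](C(C)=O)CCC(C)=C1 | intermediate
8 | 1-[(1S,2S)-2-{[(tert-butyldimethylsilyl)oxy]methyl}-4-methylcyclohex-3-en-1-yl]ethan-1-one | CC(C)(C)[Si](C)(C)OC[C@@H]1[C@@H](C(C)=O)CCC(C)=C1 | intermediate
9 | tert-butyldimethyl{[(1S,6S)-3-methyl-6-(prop-1-en-2-yl)cyclohex-2-en-1-yl]methoxy}silane | CC(C)(C)[Si](C)(C)OC[C@@H]1[C@@H](C(C)=C)CCC(C)=C1 | intermediate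
10 | [(1S,6S)-3-methyl-6-(prop-1-en-2-yl)cyclohex-2-en-1-yl]methanol | OC[C@@H]1[C@@H](C(C)=C)CCC(C)=C1 | intermediate
11 | [(1R,2S,3S,6S)-6-methyl-3-(prop-1-en-2-yl)-7-oxabicyclo[4.1.0]heptan-2-yl]methanol | OC[C@@H]1[C@@H](C(C)=C)CC[C@]2(C)O[C@H]12 | intermediate
12 | (1S,4S,5R,6R)-5-(iodomethyl)-1-methyl-4-(prop-1-en-2-yl)-7-oxabicyclo[4.1.0]heptane | IC[C@@H]1[C@@H](C(C)=C)CC[C@]2(C)O[C@H]12 | intermediate
13 | but-3-en-2-one | CC(=O)C=C | starting material
14 | (buta-1,3-dien-2-yloxy)tri(propan-2-yl)silane | C=CC(=C)O[Si](C(C)C)(C(C)C)C(C)C | intermediate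
15 | (R)-3-acryloyl-4-benzyloxazolidin-2-one | C=CC(=O)N1[C@H](Cc2ccccc2)COC1=O | starting material
16 | (R)-4-benzyl-3-[(S)-4-{[tri(propan-2-yl)silyl]oxy}cyclohex-3-ene-1-carbonyl]oxazolidin-2-one | O=C([C@H]1CCC(O[Si](C(C)C)(C(C)C)C(C)C)=CC1)N1[C@H](Cc2ccccc2)COC1=O | intermediate
17 | (R)-4-benzyl-3-[(1S,3R)-3-bromo-4-oxocyclohexane-1-carbonyl]oxazolidin-2-one | O=C([C@H]1CCC(=O)[C@H](Br)C1)N1[C@H](Cc2ccccc2)COC1=O | intermediate
18 | (R)-4-benzyl-3-[(1S,3R,4S)-3-bromo-4-hydroxy-4-methylcyclohexane-1-carbonyl]oxazolidin-2-one | O=C([C@H]1CC[C@](C)(O)[C@H](Br)C1)N1[C@H](Cc2ccccc2)COC1=O | intermediate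
19 | (R)-4-benzyl-3-[(1S,3R,4S)-3-bromo-4-methyl-4-[(triethylsilyl)oxy]cyclohexane-1-carbonyl]oxazolidin-2-one | O=C([C@H]1CC[C@](C)(O[Si](CC)(CC)CC)[C@H](Br)C1)N1[C@H](Cc2ccccc2)COC1=O | intermediate
20 | S-ethyl (1S,3R,4S)-3-bromo-4-methyl-4-[(triethylsilyl)oxy]cyclohexane-1-carbothioate | CCSC(=O)[C@H]1CC[C@](C)(O[Si](CC)(CC)CC)[C@H](Br)C1 | intermediate
21 | iodo{[(1R,2R,3S,6S)-6-methyl-3-(prop-1-en-2-yl)-7-oxabicyclo[4.1.0]heptan-2-yl]methyl}zinc | I[Zn]C[C@@H]1[C@@H](C(C)=C)CC[C@]2(C)O[C@H]12 | intermediate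
22 | 1-[(1S,3R,4S)-3-bromo-4-methyl-4-[(triethylsilyl)oxy]cyclohexyl]-2-[(1R,2R,3S,6S)-6-methyl-3-(prop-1-en-2-yl)-7-oxabicyclo[4.1.0]heptan-2-yl]ethan-1-one | O=C(C[C@@H]1[C@@H](C(C)=C)CC[C@]2(C)O[C@H]12)[C@H]1CC[C@](C)(O[Si](CC)(CC)CC)[C@H](Br)C1 | intermediate
23 | 1-[(1R,3R,4S)-3-bromo-4-methyl-4-[(triethylsilyl)oxy]cyclohexyl]-2-[(1R,2R,3S,6S)-6-methyl-3-(prop-1-en-2-yl)-7-oxabicyclo[4.1.0]heptan-2-yl]ethan-1-one | O=C(C[C@@H]1[C@@H](C(C)=C)CC[C@]2(C)O[C@H]12)[C@@H]1CC[C@](C)(O[Si](CC)(CC)CC)[C@H](Br)C1 | intermediate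
24 | {[(1S,2R,4R)-2-bromo-1-methyl-4-{3-[(1R,2R,3S,6S)-6-methyl-3-(prop-1-en-2-yl)-7-oxabicyclo[4.1.0]heptan-2-yl]prop-1-en-2-yl}cyclohexyl]oxy}triethylsilane | C=C(C[C@@H]1[C@@H](C(C)=C)CC[C@]2(C)O[C@H]12)[C@@H]1CC[C@](C)(O[Si](CC)(CC)CC)[C@H](Br)C1 | intermediate
25 | (1S,2R,4R)-2-bromo-1-methyl-4-{3-[(1R,2R,3S,6S)-6-methyl-3-(prop-1-en-2-yl)-7-oxabicyclo[4.1.0]heptan-2-yl]prop-1-en-2-yl}cyclohexan-1-ol | C=C(C[C@@H]1[C@@H](C(=C)C)CC[C@]2(C)O[C@H]12)[C@@H]1CC[C@](C)(O)[C@H](Br)C1 | target

**Step count**

Total: 19 steps. Longest linear sequence: 13 steps (steps 1–9, then 16–19); the ring B branch (steps 10–15) joins at step 16.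

**Steps most likely to fail, with fallbacks**

Step 16. The zinc insertion may stall, or zinc halide may open the trisubstituted epoxide, or acyl transfer to the α-branched thioester may be too slow. The fallback replaces the palladium-catalysed zinc chemistry by direct acyl substitution with an alkyllithium at low temperature. It sets out from 20 and 12. Thioester 20 is converted with MeNHOMe·HCl and iPrMgCl (THF, −20 °C) into (1S,3R,4S)-3-bromo-N-methoxy-N,4-dimethyl-4-[(triethylsilyl)oxy]cyclohexane-1-carboxamide F1. Iodide 12 undergoes iodine–lithium exchange with t-BuLi (2 equiv, Et2O–pentane, −78 °C) to give {[(1R,2R,3S,6S)-6-methyl-3-(prop-1-en-2-yl)-7-oxabicyclo[4.1.0]heptan-2-yl]methyl}lithium F2, which is added at −78 °C to F1. The stable chelated adduct collapses on work-up and the fallback comes back to the route at ketone 22.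

Step 17. The thermodynamic bias at C-p may be too small, or the axial-bromide conformer of the unwanted epimer may eliminate under alkoxide. The fallback sets C-p before the two rings are joined, by an epimerisation–lactonisation funnel, and sets out from 18. With DBU and catalytic DMAP (toluene, 40–60 °C) the imide α-centre epimerises. Only the epimer with the acyl group cis to the hydroxyl on C-r can transfer its activated acyl group to that hydroxyl, and it should do so irreversibly, giving (1S,4R,6R)-6-bromo-1-methyl-2-oxabicyclo[2.2.2]octan-3-one F3 and releasing the auxiliary. Me3Al/EtSH (CH2Cl2, 0 °C) opens the lactone to S-ethyl (1R,3R,4S)-3-bromo-4-hydroxy-4-methylcyclohexane-1-carbothioate F4, and TESOTf/2,6-lutidine gives S-ethyl (1R,3R,4S)-3-bromo-4-methyl-4-[(triethylsilyl)oxy]cyclohexane-1-carbothioate F5. Coupling of F5 with 21 under the step 16 conditions comes back to the route at 23.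

Step 8. Oxygen delivery may be poorly face-selective, or the isopropenyl group may be epoxidised competitively. The fallback replaces metal-directed oxygen transfer by a tethered iodocarbonate cyclisation and sets out from 10.
- Boc2O/DMAP gives tert-butyl {[(1S,6S)-3-methyl-6-(prop-1-en-2-yl)cyclohex-2-en-1-yl]methyl} carbonate F6.
- IBr (1 equiv, toluene, −85 °C) should close the cis-fused iodo cyclic carbonate (4aS,5S,8R,8aR)-8-iodo-8-methyl-5-(prop-1-en-2-yl)hexahydro-4H-benzo[d][1,3]dioxin-2-one F7. This is a 1,3-dioxan-2-one spanning the CH2O group and the oxygen on C-f, with iodine on C-e anti to that oxygen.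
- The tether forces the oxygen onto the face of the side chain. Because oxygen and iodine end up trans across the former double bond whichever alkene carbon the carbonate attacks, the stereochemical outcome does not depend on the regiochemistry of ring closure.
- K2CO3 in MeOH cleaves the carbonate, the alkoxide on C-f displaces the iodide on C-e from the rear, and the fallback comes back to the route at 11.

**Further compounds**

F1 | step 16 | (1S,3R,4S)-3-bromo-N-methoxy-N,4-dimethyl-4-[(triethylsilyl)oxy]cyclohexane-1-carboxamide | CON(C)C(=O)[C@H]1CC[C@](C)(O[Si](CC)(CC)CC)[C@H](Br)C1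
F2 | step 16 | {[(1R,2R,3S,6S)-6-methyl-3-(prop-1-en-2-yl)-7-oxabicyclo[4.1.0]heptan-2-yl]methyl}lithium | [Li]C[C@@H]1[C@@H](C(C)=C)CC[C@]2(C)O[C@H]12
F3 | step 17 | (1S,4R,6R)-6-bromo-1-methyl-2-oxabicyclo[2.2.2]octan-3-one | O=C1O[C@@]2(C)CC[C@@H]1C[C@H]2Br
F4 | step 17 | S-ethyl (1R,3R,4S)-3-bromo-4-hydroxy-4-methylcyclohexane-1-carbothioate | CCSC(=O)[C@@H]1CC[C@](C)(O)[C@H](Br)C1
F5 | step 17 | S-ethyl (1R,3R,4S)-3-bromo-4-methyl-4-[(triethylsilyl)oxy]cyclohexane-1-carbothioate | CCSC(=O)[C@@H]1CC[C@](C)(O[Si](CC)(CC)CC)[C@H](Br)C1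
F6 | step 8 | tert-butyl {[(1S,6S)-3-methyl-6-(prop-1-en-2-yl)cyclohex-2-en-1-yl]methyl} carbonate | CC(C)(C)OC(=O)OC[C@@H]1[C@@H](C(C)=C)CCC(C)=C1
F7 | step 8 | (4aS,5S,8R,8aR)-8-iodo-8-methyl-5-(prop-1-en-2-yl)hexahydro-4H-benzo[d][1,3]dioxin-2-one | O=C1OC[C@@H]2[C@@H](C(C)=C)CC[C@@](C)(I)[C@@H]2O1
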